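**Assumptions**
- (+)-Genipin (CAS 6902-77-8) is sold by the gram and is taken as the chiral-pool starting material.
- Iridoid numbering is used: C1 acetal, O2, C3=C4, C5/C9 ring fusion, C6, C7, C8, C10 = CH2 on C8, C11 = CH2 on C4. β is the face carrying H-5 and H-9.
- Silylating agents, hydride, fluoride and oxidant are treated as reagents and are not numbered.

**Reading of the target:** (1S,4aS,6S,7R,7aS), which is 1S,5S,7S,8R,9S in iridoid numbering. H-5, H-9, the 1-O-acyl group, 7-OH and C10 are all β, and 8-OH is α. The 7,8-diol is therefore trans. C1, C5 and C9 are spatially identical to those of genipin.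

## Retrosynthetic overview
1. The target comes from the 7β,8β-epoxy-10-acetate 10. The acetate opens the epoxide at C8 from the α-face, and water then hydrolyses the acetoxonium ion. This inverts C8, keeps the C7–O bond, and leaves the acetate on C10.
2. Compound 10 comes from hydroxyl-directed β-face epoxidation of the C10 allylic alcohol 7, followed by acetylation.
3. Compound 7 comes from double isovalerylation of the C1-lactol/C11-alcohol 4, with C10 masked as its TBS ether.
4. Compound 4 comes from DIBAL reduction of the C11 methyl ester of orthogonally silylated genipin (1-OTES, 10-OTBS).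
5. Neither carbocyclic nor pyran ring is built, because the cis-fused cyclopenta[c]pyran (C1, C5, C9) is bought. Only transient rings form: the oxirane first, then the spiro-dioxolanylium ion.

## Route

**Step 1**
Reactants: 1, (+)-genipin
Product: 2, 10-O-TBS-1-O-TES-genipin (1β-OSiEt3; 1S,4aS,7aS)
Conditions: TBSCl (1.05 equiv), imidazole, DMF, 0 °C; then TESCl (1.3 equiv), 0 °C → rt, one pot
Reagents that add atoms: TBSCl, CC(C)(C)[Si](C)(C)Cl; TESCl, CC[Si](CC)(CC)Cl
Why: In this chemoselective silylation the primary allylic OH takes the bulky TBS group first, and the lactol OH is then capped with the more labile TES group, so ring-opening to the C1 aldehyde cannot occur in step 2; no stereocentre is touched.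

**Step 2**
Reactants: 2
Product: 3, the C11 primary alcohol (4-hydroxymethyl enol ether) with 1-OTES and 10-OTBS retained
Conditions: DIBAL-H (2.5 equiv), CH2Cl2, −78 °C; aq. Rochelle salt; Et3N-buffered silica
Reagents that add atoms: none
Why: DIBAL-H reduces the β-alkoxyacrylate (vinylogous carbonate) in a 1,2-sense to the allylic alcohol, and the silyl ethers, acetal and alkenes are inert at −78 °C.

**Step 3**
Reactants: 3
Product: 4, the 1β-lactol/C11-alcohol diol with 10-OTBS retained (1R,4aS,7aS)
Conditions: TBAF/AcOH (1:1, 1.1 equiv), THF, −20 °C, 30 min; pH 7 work-up; used crude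
Reagents that add atoms: none
Why: In this chemoselective fluoride desilylation the anomeric TES ether has a lactolate leaving group and a small silyl group, so it cleaves far faster than the primary TBS ether.

**Step 4**
Reactants: 4; 5, isovaleric anhydride
Product: 6, 1β,11-bis-O-isovaleryl-10-O-TBS compound (1S,4aS,7aS)
Conditions: 5 (3 equiv), Et3N, DMAP (0.2 equiv), CH2Cl2, 0 °C
Reagents that add atoms: isovaleric anhydride, CC(C)CC(=O)OC(=O)CC(C)C
Why: DMAP-catalysed acylation esterifies both free hydroxyls, and C1 is fixed as the pseudo-axial β-ester favoured by the anomeric effect, which is the configuration of genipin and the natural valepotriates (any minor epimer is removed by chromatography).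

**Step 5**
Reactants: 6
Product: 7, 1β,11-bis-O-isovaleryl C10 allylic alcohol
Conditions: HF·pyridine, excess pyridine, THF, 0 °C → rt
Reagents that add atoms: none
Why: Buffered HF desilylation removes the primary TBS group without the base that would cleave or migrate the acylal or the esters, and without enough acidity to ionise the enol ether.

**Step 6**
Reactants: 7
Product: 8, 7β,8β-epoxy-10-ol (7S,8S, iridoid numbering), bis-isovalerate
Conditions: VO(acac)2 (5 mol %), t-BuOOH (decane, 1.5 equiv), CH2Cl2, 0 °C → rt
Reagents that add atoms: tert-butyl hydroperoxide, CC(C)(C)OO (adds O)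
Why: In this Sharpless–Michaelson vanadium-catalysed directed epoxidation the C10 vanadate restricts oxidation to C7=C8 and spares the undirected enol ether, and oxygen arrives on the convex β-face (H-5/H-9 side) because the folded pyran blocks the α-face, which sets C7 and provisionally C8.

**Step 7**
Reactants: 8; 9, acetic anhydride
Product: 10, 7β,8β-epoxy-10-acetate (an isomer of didrovaltrate, C22H32O8)
Conditions: Ac2O (1.5 equiv), pyridine, DMAP (cat.), CH2Cl2, 0 °C
Reagents that add atoms: acetic anhydride, CC(=O)OC(C)=O
Why: Simple O-acetylation installs the final C10 acetate, which is also the internal nucleophile for step 8, and the epoxide and esters are inert.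

**Step 8**
Reactants: 10
Product: 11, the target (1S,4aS,6S,7R,7aS)
Conditions: BF3·OEt2 (1.0 equiv), CH2Cl2, −78 °C, 20 min; then THF/H2O–NaHCO3, −78 → 0 °C
Reagents that add atoms: water, O
Why: This is a Lewis-acid epoxide opening with Winstein-type anchimeric assistance, in which the acetate carbonyl attacks tertiary C8 anti to the epoxide C–O bond (5-exo, α-face, inversion) to give a spiro-acetoxonium ion while C7–O stays β, and water then hydrolyses it to 8α-OH/10-OAc (any tertiary acetate shifts to the favoured primary position).

## Compound list
| No. | Name | SMILES | Role |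
|---|---|---|---|
| 1 | (+)-Genipin | OCC1=CC[C@@H]2C(C(=O)OC)=CO[C@@H](O)[C@H]12 | starting material |
| 2 | 10-O-TBS-1-O-TES-genipin | CC(C)(C)[Si](C)(C)OCC1=CC[C@@H]2C(C(=O)OC)=CO[C@@H](O[Si](CC)(CC)CC)[C@H]12 | intermediate |
| 3 | C11 alcohol, 1-OTES, 10-OTBS | CC(C)(C)[Si](C)(C)OCC1=CC[C@@H]2C(CO)=CO[C@@H](O[Si](CC)(CC)CC)[C@H]12 | intermediate |
| 4 | 1-lactol/11-ol, 10-OTBS | CC(C)(C)[Si](C)(C)OCC1=CC[C@@H]2C(CO)=CO[C@@H](O)[C@H]12 | intermediate |
| 5 | Isovaleric anhydride | CC(C)CC(=O)OC(=O)CC(C)C | starting material |
| 6 | 1β,11-bis-isovalerate, 10-OTBS | CC(C)(C)[Si](C)(C)OCC1=CC[C@@H]2C(COC(=O)CC(C)C)=CO[C@@H](OC(=O)CC(C)C)[C@H]12 | intermediate |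
| 7 | 1β,11-bis-isovalerate, 10-OH | OCC1=CC[C@@H]2C(COC(=O)CC(C)C)=CO[C@@H](OC(=O)CC(C)C)[C@H]12 | intermediate |
| 8 | 7β,8β-epoxy-10-ol | OC[C@]12O[C@H]1C[C@@H]1C(COC(=O)CC(C)C)=CO[C@@H](OC(=O)CC(C)C)[C@H]21 | intermediate |
| 9 | Acetic anhydride | CC(=O)OC(C)=O | starting material |
| 10 | 7β,8β-epoxy-10-acetate | CC(=O)OC[C@]12O[C@H]1C[C@@H]1C(COC(=O)CC(C)C)=CO[C@@H](OC(=O)CC(C)C)[C@H]21 | intermediate |
| 11 | CID42638123 | CC(=O)OC[C@]1(O)[C@H]2[C@H](OC(=O)CC(C)C)OC=C(COC(=O)CC(C)C)[C@H]2C[C@@H]1O | target |

## Summary
**Total steps:** 8, or 9 if the mono-TBS ether in step 1 is isolated.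
**Longest linear sequence:** 8, fully linear from genipin.

**Steps most likely to fail**
1. **Step 8.**
   - Risks: Meinwald hydride shift to the 7-ketone, Ferrier-type ionisation of the C11 ester, and a mixture of acetate regioisomers.
   - Fallback: move the C8 inversion to the methyl-ester stage, where the enol ether is acid-robust.
   - Sequence: 10-O-acetyl-1-O-TES-genipin is treated with mCPBA and then BF3.
   - The acetoxonium ion is quenched with MeOH/Et3N to give the spiro 8,10-orthoacetate.
   - 7-OH is silylated and the material is carried through DIBAL and bis-isovalerylation.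
   - The 8-OH/10-OAc pair is released at the end by pH 4–5 orthoester hydrolysis and desilylation.
2. **Step 6.**
   - Risks: poor β/α facial selectivity and oxidation of the electron-rich enol ether.
   - Fallback: epoxidise first, on 1-O-TES-genipin, which has a free C10-OH and a C3=C4 bond deactivated by the CO2Me group.
   - Use reagent control there: Katsuki–Sharpless epoxidation with L-(+)-DIPT, which gives the 2S-type epoxide (8S here).
   - Then silylate C10 and carry the epoxide through steps 2–5.
3. **Steps 3 and 4.**
   - Risks: the electron-rich lactol diol 4 is fragile, and the C1 anomer ratio may be poor.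
   - Fallback: never liberate 4. Isovalerylate the C11-OH of 3 first.
   - Then exchange 1-OTES directly for the ester by fluoride-triggered acyl transfer (CsF or TBAT with isovaleric anhydride present), so the lactolate is trapped as it forms. This adds one step.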